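**Retrosynthetic overview**
1. Target 26 ⇐ tricyclic hydroxy isobutyrate 22 by angeloylation at C1, then oxidation at C6 and conjugation of the exocyclic alkene.
2. Key disconnection C10–C11 (closes the seven-membered ring last): a C1–C11 epoxide is opened by trivalent titanium to a tertiary C11 radical (epoxide carbon with reversed polarity) that adds to the C10 tosylhydrazone; loss of sulfinate and N2 leaves C10–H.
3. Cyclobutane and six-membered ring in one step: intramolecular vinylketene–alkene [2+2] of a (5S,9S)-5,9-disilyloxyfarnesoic acid gives bicyclo[3.1.1]heptan-6-one 15.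
4. The C15 chain comes from two iterative catalytic asymmetric vinylogous Mukaiyama aldol reactions of prenal 3 with silyl dienolate 2 (from ethyl 3-methylbut-2-enoate 1).
5. Ring order: six-membered ring + cyclobutane together, then the seven-membered ring.

Assumption: the SMILES is taken as drawn (a 7,8-diacyloxylongipin-2-en-1-one); the (S,S)-bisphosphoramide is taken to direct dienolate attack to the Si face of enals, and if the sense proves opposite the (R,R)-catalyst is used in steps 2 and 6.

Locants used below: C1 = CH–O-angeloyl, C2 = CH–O-isobutyryl, C3 = CH2, C4 = C(CH3), C5 = CH next to C=O, C6 = C=O, C7 = CH=, C8 = C(CH3)=, C9 = CH, C10 = CH, C11 = C(CH3)2; the cyclobutane is C4–C5–C10–C9.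

**Step 1**
Reactants: 1 ethyl 3-methylbut-2-enoate
Product: 2 tert-butyl[(1-ethoxy-3-methylbuta-1,3-dien-1-yl)oxy]dimethylsilane
Conditions: LiN(i-Pr)2, THF/DMPU, −78 °C; TBSCl, −78 °C to rt; distil
Reagents that add atoms: tert-butyl(chloro)dimethylsilane (TBSCl), CC(C)(C)[Si](C)(C)Cl
Why: Kinetic γ-deprotonation of the enoate gives the extended lithium dienolate, which is O-silylated (silyl ketene acetal formation); no stereocentre is formed.

**Step 2**
Reactants: 3 3-methylbut-2-enal (prenal); 2 silyl dienolate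
Product: 5 ethyl (2E,5S)-5-hydroxy-3,7-dimethylocta-2,6-dienoate, via trichlorosilyl ether 4 (not isolated)
Conditions: SiCl4 (1.1 equiv), (S,S)-binaphthyldiamine-derived bisphosphoramide (5 mol %), i-Pr2NEt (10 mol %), CH2Cl2, −78 °C; aq NaHCO3
Reagents that add atoms: none
Why: Lewis-base-activated SiCl4 vinylogous Mukaiyama aldol (Denmark type): the dienolate reacts at its γ-carbon through an open transition state to give the E enoate, and the chiral phosphoramide-bound silyl cation exposes the Si face of the enal, setting C2 (chain C5) as S.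

**Step 3**
Reactants: 5 hydroxy ester
Product: 6 ethyl (2E,5S)-3,7-dimethyl-5-(triethylsilyloxy)octa-2,6-dienoate
Conditions: Et3SiCl, imidazole, DMF, 0 °C
Reagents that add atoms: chlorotriethylsilane, CC[Si](Cl)(CC)CC
Why: Standard silylation of the secondary allylic alcohol; the TES group is chosen because it can later be removed in the presence of a TBS ether.

**Step 4**
Reactants: 6 TES ether ester
Product: 7 (2E,5S)-3,7-dimethyl-5-(triethylsilyloxy)octa-2,6-dien-1-ol
Conditions: i-Bu2AlH (2.2 equiv), CH2Cl2, −78 °C; aq potassium sodium tartrate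
Reagents that add atoms: none
Why: 1,2-Reduction of the conjugated ester by the aluminium hydride gives the allylic alcohol without touching the alkene geometry or the silyl ether.

**Step 5**
Reactants: 7 allylic alcohol
Product: 8 (2E,5S)-3,7-dimethyl-5-(triethylsilyloxy)octa-2,6-dienal
Conditions: MnO2, CH2Cl2, rt
Reagents that add atoms: none
Why: Chemoselective allylic oxidation with MnO2 gives the E enal without isomerisation.

**Step 6**
Reactants: 8 enal; 2 silyl dienolate
Product: 10 ethyl (2E,5S,6E,9S)-5-hydroxy-3,7,11-trimethyl-9-(triethylsilyloxy)dodeca-2,6,10-trienoate, via trichlorosilyl ether 9 (not isolated)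
Conditions: SiCl4 (1.1 equiv), (S,S)-bisphosphoramide (5 mol %), i-Pr2NEt (10 mol %), CH2Cl2, −78 °C; aq NaHCO3
Reagents that add atoms: none
Why: Second vinylogous Mukaiyama aldol under the same catalyst control (Si-face attack) sets the carbinol that becomes C6 (chain C5) as S; the remote silyloxy stereocentre does not compete with the catalyst.

**Step 7**
Reactants: 10 hydroxy ester
Product: 11 ethyl (2E,5S,6E,9S)-5-(tert-butyldimethylsilyloxy)-3,7,11-trimethyl-9-(triethylsilyloxy)dodeca-2,6,10-trienoate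
Conditions: TBSCl, imidazole, DMF, rt
Reagents that add atoms: tert-butyl(chloro)dimethylsilane (TBSCl), CC(C)(C)[Si](C)(C)Cl
Why: Silylation of the secondary allylic alcohol; the TBS ether is stable to all steps up to step 16 and is bulky enough to control the cycloaddition face.

**Step 8**
Reactants: 11 bis-silyl ether ester
Product: 12 (2E,5S,6E,9S)-5-(tert-butyldimethylsilyloxy)-3,7,11-trimethyl-9-(triethylsilyloxy)dodeca-2,6,10-trienoic acid
Conditions: LiOH, THF/H2O, rt; 1 M HCl to pH 4, 0 °C
Reagents that add atoms: lithium hydroxide, [Li+].[OH-]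
Why: Saponification of the ethyl ester; both secondary silyl ethers survive aqueous LiOH and the brief mild acidification.

**Step 9**
Reactants: 12 acid
Product: 15 (1R,4S,5R,7R)-4-(tert-butyldimethylsilyloxy)-7-methyl-2-methylidene-7-[(2S)-4-methyl-2-(triethylsilyloxy)pent-3-en-1-yl]bicyclo[3.1.1]heptan-6-one, via acid chloride 13 (not isolated), via vinylketene 14 (not isolated)
Conditions: 1-chloro-N,N,2-trimethylprop-1-en-1-amine, CH2Cl2, 0 °C; then slow addition to Et3N (3 equiv), toluene, 110 °C, high dilution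
Reagents that add atoms: none
Why: Snider/Corey-type intramolecular vinylketene–alkene [2+2]: γ-deprotonation at the 3-methyl group gives the vinylketene, whose carbonyl carbon bonds to the CH terminus (C5) and whose α-carbon bonds to the fully substituted C4, giving the bridged bicyclo[3.1.1]heptan-6-one; suprafacial addition to the 6E alkene puts the C4 methyl syn to the three-carbon bridge and the side chain anti, and 1,3-allylic strain (the H on the silyloxy carbon eclipses the alkene, the silyloxy group turns away from the C4 methyl) selects the alkene face, so the C6 stereocentre fixes C4, C5 and C9.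

**Step 10**
Reactants: 15 bicyclic ketone
Product: 16 (1R,4S,5R,7R)-4-(tert-butyldimethylsilyloxy)-7-[(2S)-2-hydroxy-4-methylpent-3-en-1-yl]-7-methyl-2-methylidenebicyclo[3.1.1]heptan-6-one
Conditions: HF·pyridine, pyridine, THF, 0 °C
Reagents that add atoms: none
Why: Buffered fluoride cleaves the TES ether much faster than the hindered secondary TBS ether (selective desilylation).

**Step 11**
Reactants: 16 allylic alcohol
Product: 17 (1R,4S,5R,7R)-4-(tert-butyldimethylsilyloxy)-7-{(2S)-2-[(2R)-3,3-dimethyloxiran-2-yl]-2-hydroxyethyl}-7-methyl-2-methylidenebicyclo[3.1.1]heptan-6-one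
Conditions: VO(acac)2 (5 mol %), t-BuOOH (1.5 equiv), CH2Cl2, 0 °C to rt
Reagents that add atoms: tert-butyl hydroperoxide, CC(C)(C)OO
Why: Hydroxyl-directed vanadium-catalysed epoxidation (Sharpless–Michaelson type) touches only the allylic C1=C11 alkene; 1,3-allylic strain with the cis methyl gives the threo epoxy alcohol (about 6:1 expected from simple models, minor isomer removed), which sets C1, and no peracid is present to cause Baeyer–Villiger oxidation of the cyclobutanone.

**Step 12**
Reactants: 17 epoxy alcohol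
Product: 18 (1S)-1-[(2R)-3,3-dimethyloxiran-2-yl]-2-[(1R,4S,5R,7R)-4-(tert-butyldimethylsilyloxy)-7-methyl-2-methylidene-6-oxobicyclo[3.1.1]heptan-7-yl]ethyl 2-methylpropanoate
Conditions: (i-PrCO)2O, Et3N, DMAP (10 mol %), CH2Cl2, 0 °C to rt
Reagents that add atoms: isobutyric anhydride, CC(C)C(=O)OC(=O)C(C)C
Why: DMAP-catalysed acylation installs the final C2 isobutyrate with retention and at the same time protects the alcohol for the radical step.

**Step 13**
Reactants: 18 epoxy keto ester
Product: 19 tosylhydrazone of 18 at the cyclobutanone carbon C10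
Conditions: TsNHNH2 (1.2 equiv), 4 Å sieves, THF, 40 °C
Reagents that add atoms: 4-methylbenzenesulfonohydrazide, Cc1ccc(cc1)S(=O)(=O)NN
Why: Neutral hydrazone condensation at the strained, non-enolisable cyclobutanone (the same carbonyl reactivity that allows Wolff–Kishner removal in related bicyclo[3.1.1]heptan-6-ones); the epoxide and ester are untouched.

**Step 14**
Reactants: 19 tosylhydrazone
Product: 22 (1R,2R,4S,5S,7S,8R,11S)-11-(tert-butyldimethylsilyloxy)-5-hydroxy-2,6,6-trimethyl-9-methylidenetricyclo[5.4.0.0^{2,8}]undecan-4-yl 2-methylpropanoate, via tosylhydrazine 20 (not isolated), via alkyldiazene 21 (not isolated)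
Conditions: Cp2TiCl2 (20 mol %), Zn dust (3 equiv), 2,4,6-collidine hydrochloride (2.5 equiv), THF (0.01 M), rt; then NaOAc, EtOH, 60 °C
Reagents that add atoms: none
Why: Proposed new method: Cp2TiCl (trivalent titanium, formed from Cp2TiCl2 and Zn) opens the trisubstituted epoxide by electron transfer to the tertiary β-titanoxy radical at C11 (Nugent–RajanBabu/Gansäuer reductive epoxide opening, which turns the electrophilic epoxide carbon into a nucleophilic one), this radical adds 7-exo to the electrophilic hydrazone carbon C10 from the only face the C4 tether can reach, the hydrazinyl radical is reduced and protonated to 20, and Caglioti-type loss of sulfinate and then N2 from 21 leaves H at C10 on the face of the three-carbon bridge, the only one open in the cage; the closest known reactions are titanocene-mediated epoxide–carbonyl and epoxide–alkene radical cyclisations and radical additions to sulfonylhydrazones or N-aziridinylimines followed by loss of N2.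

**Step 15**
Reactants: 22 tricyclic alcohol
Product: 23 (1R,2R,4S,5S,7S,8R,11S)-11-(tert-butyldimethylsilyloxy)-2,6,6-trimethyl-9-methylidene-4-[(2-methylpropanoyl)oxy]tricyclo[5.4.0.0^{2,8}]undecan-5-yl (2Z)-2-methylbut-2-enoate
Conditions: angelic acid, 2,4,6-trichlorobenzoyl chloride, Et3N, toluene, rt; then 22, 80 °C
Reagents that add atoms: angelic acid ((2Z)-2-methylbut-2-enoic acid), C/C=C(/C)C(O)=O
Why: Yamaguchi-type mixed-anhydride esterification run without DMAP, the established way to acylate hindered alcohols with angelic acid without Z-to-E isomerisation; the isobutyrate stays on the less hindered C2 oxygen, which is also its thermodynamic position.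

**Step 16**
Reactants: 23 silyl ether diester
Product: 24 (1R,2R,4S,5S,7S,8R,11S)-11-hydroxy-2,6,6-trimethyl-9-methylidene-4-[(2-methylpropanoyl)oxy]tricyclo[5.4.0.0^{2,8}]undecan-5-yl (2Z)-2-methylbut-2-enoate
Conditions: HF·pyridine, THF, 0 °C to rt
Reagents that add atoms: none
Why: Fluoride-mediated cleavage of the secondary TBS ether under mildly acidic conditions leaves both esters and the angelate geometry intact.

**Step 17**
Reactants: 24 hydroxy diester
Product: 26 (1R,2R,4S,5S,7S,8R)-2,6,6,9-tetramethyl-4-[(2-methylpropanoyl)oxy]-11-oxotricyclo[5.4.0.0^{2,8}]undec-9-en-5-yl (2Z)-2-methylbut-2-enoate, via methylidene ketone 25 (not isolated)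
Conditions: Dess–Martin periodinane, CH2Cl2, 0 °C to rt; wash aq Na2S2O3/NaHCO3; crude, DBU (0.2 equiv), CH2Cl2, 0 °C
Reagents that add atoms: none
Why: Dess–Martin oxidation of the C6 carbinol gives the β,γ-unsaturated ketone, and DBU moves the exocyclic double bond into conjugation through the C7 dienolate (C5 is a bridgehead and cannot enolise), giving the verbenone-type enone of the target.

**Compound list**
1 | ethyl 3-methylbut-2-enoate | CCOC(=O)C=C(C)C | starting material
2 | tert-butyl[(1-ethoxy-3-methylbuta-1,3-dien-1-yl)oxy]dimethylsilane (ketene acetal geometry not defined) | CCOC(=CC(C)=C)O[Si](C)(C)C(C)(C)C | intermediate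
3 | 3-methylbut-2-enal (prenal) | CC(C)=CC=O | starting material
4 | ethyl (2E,5S)-3,7-dimethyl-5-(trichlorosilyloxy)octa-2,6-dienoate | CCOC(=O)/C=C(\C)C[C@H](O[Si](Cl)(Cl)Cl)C=C(C)C | intermediate
5 | ethyl (2E,5S)-5-hydroxy-3,7-dimethylocta-2,6-dienoate | CCOC(=O)/C=C(\C)C[C@H](O)C=C(C)C | intermediate
6 | ethyl (2E,5S)-3,7-dimethyl-5-(triethylsilyloxy)octa-2,6-dienoate | CCOC(=O)/C=C(\C)C[C@H](O[Si](CC)(CC)CC)C=C(C)C | intermediate
7 | (2E,5S)-3,7-dimethyl-5-(triethylsilyloxy)octa-2,6-dien-1-ol | OC/C=C(\C)C[C@H](O[Si](CC)(CC)CC)C=C(C)C | intermediate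
8 | (2E,5S)-3,7-dimethyl-5-(triethylsilyloxy)octa-2,6-dienal | O=C/C=C(\C)C[C@H](O[Si](CC)(CC)CC)C=C(C)C | intermediate
9 | ethyl (2E,5S,6E,9S)-3,7,11-trimethyl-5-(trichlorosilyloxy)-9-(triethylsilyloxy)dodeca-2,6,10-trienoate | CCOC(=O)/C=C(\C)C[C@H](O[Si](Cl)(Cl)Cl)/C=C(\C)C[C@H](O[Si](CC)(CC)CC)C=C(C)C | intermediate
10 | ethyl (2E,5S,6E,9S)-5-hydroxy-3,7,11-trimethyl-9-(triethylsilyloxy)dodeca-2,6,10-trienoate | CCOC(=O)/C=C(\C)C[C@H](O)/C=C(\C)C[C@H](O[Si](CC)(CC)CC)C=C(C)C | intermediate
11 | ethyl (2E,5S,6E,9S)-5-(tert-butyldimethylsilyloxy)-3,7,11-trimethyl-9-(triethylsilyloxy)dodeca-2,6,10-trienoate | CCOC(=O)/C=C(\C)C[C@H](O[Si](C)(C)C(C)(C)C)/C=C(\C)C[C@H](O[Si](CC)(CC)CC)C=C(C)C | intermediate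
12 | (2E,5S,6E,9S)-5-(tert-butyldimethylsilyloxy)-3,7,11-trimethyl-9-(triethylsilyloxy)dodeca-2,6,10-trienoic acid | OC(=O)/C=C(\C)C[C@H](O[Si](C)(C)C(C)(C)C)/C=C(\C)C[C@H](O[Si](CC)(CC)CC)C=C(C)C | intermediate
13 | (2E,5S,6E,9S)-5-(tert-butyldimethylsilyloxy)-3,7,11-trimethyl-9-(triethylsilyloxy)dodeca-2,6,10-trienoyl chloride | ClC(=O)/C=C(\C)C[C@H](O[Si](C)(C)C(C)(C)C)/C=C(\C)C[C@H](O[Si](CC)(CC)CC)C=C(C)C | intermediate
14 | (5S,6E,9S)-5-(tert-butyldimethylsilyloxy)-7,11-dimethyl-3-methylidene-9-(triethylsilyloxy)dodeca-1,6,10-trien-1-one (vinylketene) | O=C=CC(=C)C[C@H](O[Si](C)(C)C(C)(C)C)/C=C(\C)C[C@H](O[Si](CC)(CC)CC)C=C(C)C | intermediate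
15 | (1R,4S,5R,7R)-4-(tert-butyldimethylsilyloxy)-7-methyl-2-methylidene-7-[(2S)-4-methyl-2-(triethylsilyloxy)pent-3-en-1-yl]bicyclo[3.1.1]heptan-6-one (7-methyl syn to the C2–C4 bridge) | CC(C)=C[C@@H](O[Si](CC)(CC)CC)C[C@@]1(C)[C@@H]2[C@@H](O[Si](C)(C)C(C)(C)C)CC(=C)[C@H]1C2=O | intermediate
16 | (1R,4S,5R,7R)-4-(tert-butyldimethylsilyloxy)-7-[(2S)-2-hydroxy-4-methylpent-3-en-1-yl]-7-methyl-2-methylidenebicyclo[3.1.1]heptan-6-one | CC(C)=C[C@@H](O)C[C@@]1(C)[C@@H]2[C@@H](O[Si](C)(C)C(C)(C)C)CC(=C)[C@H]1C2=O | intermediate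
17 | (1R,4S,5R,7R)-4-(tert-butyldimethylsilyloxy)-7-{(2S)-2-[(2R)-3,3-dimethyloxiran-2-yl]-2-hydroxyethyl}-7-methyl-2-methylidenebicyclo[3.1.1]heptan-6-one | CC1(C)O[C@@H]1[C@@H](O)C[C@@]2(C)[C@@H]3[C@@H](O[Si](C)(C)C(C)(C)C)CC(=C)[C@H]2C3=O | intermediate
18 | (1S)-1-[(2R)-3,3-dimethyloxiran-2-yl]-2-[(1R,4S,5R,7R)-4-(tert-butyldimethylsilyloxy)-7-methyl-2-methylidene-6-oxobicyclo[3.1.1]heptan-7-yl]ethyl 2-methylpropanoate | CC1(C)O[C@@H]1[C@@H](OC(=O)C(C)C)C[C@@]2(C)[C@@H]3[C@@H](O[Si](C)(C)C(C)(C)C)CC(=C)[C@H]2C3=O | intermediate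
19 | tosylhydrazone of 18 at the cyclobutanone carbon (C=N geometry not defined, other centres as in 18) | CC1(C)O[C@@H]1[C@@H](OC(=O)C(C)C)C[C@@]2(C)[C@@H]3[C@@H](O[Si](C)(C)C(C)(C)C)CC(=C)[C@H]2C3=NNS(=O)(=O)c1ccc(C)cc1 | intermediate
20 | tricyclic N-alkyl-N′-tosylhydrazine: 22 carrying NH–NHTs in place of H at C10 (ring fusion as in 22) | O[C@@H]1[C@@H](OC(=O)C(C)C)C[C@@]2(C)[C@@H]3[C@@H](O[Si](C)(C)C(C)(C)C)CC(=C)[C@H]2[C@]3(NNS(=O)(=O)c4ccc(C)cc4)C1(C)C | intermediate
21 | tricyclic alkyldiazene: 22 carrying N=NH in place of H at C10 | O[C@@H]1[C@@H](OC(=O)C(C)C)C[C@@]2(C)[C@@H]3[C@@H](O[Si](C)(C)C(C)(C)C)CC(=C)[C@H]2[C@]3(N=N)C1(C)C | intermediate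
22 | (1R,2R,4S,5S,7S,8R,11S)-11-(tert-butyldimethylsilyloxy)-5-hydroxy-2,6,6-trimethyl-9-methylidenetricyclo[5.4.0.0^{2,8}]undecan-4-yl 2-methylpropanoate | O[C@@H]1[C@@H](OC(=O)C(C)C)C[C@@]2(C)[C@@H]3[C@@H](O[Si](C)(C)C(C)(C)C)CC(=C)[C@H]2[C@@H]3C1(C)C | intermediate
23 | (1R,2R,4S,5S,7S,8R,11S)-11-(tert-butyldimethylsilyloxy)-2,6,6-trimethyl-9-methylidene-4-[(2-methylpropanoyl)oxy]tricyclo[5.4.0.0^{2,8}]undecan-5-yl (2Z)-2-methylbut-2-enoate | C/C=C(/C)C(=O)O[C@@H]1[C@@H](OC(=O)C(C)C)C[C@@]2(C)[C@@H]3[C@@H](O[Si](C)(C)C(C)(C)C)CC(=C)[C@H]2[C@@H]3C1(C)C | intermediate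
24 | (1R,2R,4S,5S,7S,8R,11S)-11-hydroxy-2,6,6-trimethyl-9-methylidene-4-[(2-methylpropanoyl)oxy]tricyclo[5.4.0.0^{2,8}]undecan-5-yl (2Z)-2-methylbut-2-enoate | C/C=C(/C)C(=O)O[C@@H]1[C@@H](OC(=O)C(C)C)C[C@@]2(C)[C@@H]3[C@@H](O)CC(=C)[C@H]2[C@@H]3C1(C)C | intermediate
25 | (1R,2R,4S,5S,7S,8R)-2,6,6-trimethyl-9-methylidene-4-[(2-methylpropanoyl)oxy]-11-oxotricyclo[5.4.0.0^{2,8}]undecan-5-yl (2Z)-2-methylbut-2-enoate | C/C=C(/C)C(=O)O[C@@H]1[C@@H](OC(=O)C(C)C)C[C@@]2(C)[C@@H]3C(=O)CC(=C)[C@H]2[C@@H]3C1(C)C | intermediate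
26 | (1R,2R,4S,5S,7S,8R)-2,6,6,9-tetramethyl-4-[(2-methylpropanoyl)oxy]-11-oxotricyclo[5.4.0.0^{2,8}]undec-9-en-5-yl (2Z)-2-methylbut-2-enoate | C/C=C(/C)C(=O)O[C@@H]1[C@@H](OC(=O)C(C)C)C[C@@]2(C)[C@@H]3C(=O)C=C(C)[C@H]2[C@@H]3C1(C)C | target

**Totals**
Total step count: 17. Longest linear sequence: 17 steps (1 to 26; prenal 3 enters at step 2 and dienolate 2 is used again in step 6).

**Three steps most likely to fail**

Step 14 (key ring closure). The tertiary radical must close a seven-membered ring onto a hindered C=N faster than it is reduced to C11–H or eliminated to the allylic alcohol, and the combination of epoxide opening with a tosylhydrazone acceptor is untested. Fallback: the route leaves at 18 and replaces electron-transfer epoxide opening by a tin hydride chain reaction with a different radical source and acceptor. The epoxide is opened at its tertiary carbon with pyridinium hydrobromide to give the tertiary bromohydrin F1. Condensation of the cyclobutanone with 1-amino-2-phenylaziridine (made from styrene glycol dimesylate and hydrazine) gives the N-aziridinylimine F2. Slow addition of Bu3SnH/AIBN in benzene at 80 °C abstracts bromine, the tertiary radical cyclises onto the imine carbon, styrene and N2 are lost, and hydrogen transfer to C10 gives 22, where the route is rejoined.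

Step 9 (ketene [2+2]). The alkene carries an allylic silyloxy group that lowers its nucleophilicity, and the yield and facial selectivity at 110 °C are uncertain. Fallback: the route leaves at 12 and uses a more electrophilic keteniminium ion at lower temperature. Coupling of the acid with pyrrolidine gives the pyrrolidine amide F3. Treatment with Tf2O and 2,4,6-collidine in 1,2-dichloroethane generates the vinylketeniminium ion, which undergoes the same intramolecular [2+2] to the cyclobutaniminium triflate F4. Aqueous NaHCO3 hydrolysis gives 15, where the route is rejoined.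

Step 15 (angeloylation). The C1 alcohol is flanked by the quaternary C11 and the C2 ester, and forcing conditions risk Z-to-E isomerisation or acyl migration. Fallback: the route leaves at 22 and builds the Z alkene after the ester bond is in place. Carbodiimide coupling with 2-[bis(2,2,2-trifluoroethoxy)phosphoryl]propanoic acid gives the phosphonopropionate ester F5. Still–Gennari olefination with acetaldehyde (KN(SiMe3)2, 18-crown-6, THF, −78 °C) gives the Z-trisubstituted enoate, that is 23, where the route is rejoined.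

**Further compounds**
F1 | step 14 | tertiary bromohydrin from 18 (Br at C11, OH at C1, other centres as in 18) | CC(C)(Br)[C@H](O)[C@@H](OC(=O)C(C)C)C[C@@]2(C)[C@@H]3[C@@H](O[Si](C)(C)C(C)(C)C)CC(=C)[C@H]2C3=O
F2 | step 14 | N-(2-phenylaziridin-1-yl)imine of F1 at the cyclobutanone carbon | CC(C)(Br)[C@H](O)[C@@H](OC(=O)C(C)C)C[C@@]2(C)[C@@H]3[C@@H](O[Si](C)(C)C(C)(C)C)CC(=C)[C@H]2C3=NN4CC4c5ccccc5
F3 | step 9 | pyrrolidine amide of acid 12 | O=C(/C=C(\C)C[C@H](O[Si](C)(C)C(C)(C)C)/C=C(\C)C[C@H](O[Si](CC)(CC)CC)C=C(C)C)N1CCCC1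
F4 | step 9 | cyclobutaniminium triflate corresponding to ketone 15 (pyrrolidinium ylidene at C10) | CC(C)=C[C@@H](O[Si](CC)(CC)CC)C[C@@]1(C)[C@@H]2[C@@H](O[Si](C)(C)C(C)(C)C)CC(=C)[C@H]1C2=[N+]3CCCC3.[O-]S(=O)(=O)C(F)(F)F
F5 | step 15 | 2-[bis(2,2,2-trifluoroethoxy)phosphoryl]propanoate ester of 22 at the C1 oxygen (phosphonate α-carbon not defined) | CC(C(=O)O[C@@H]1[C@@H](OC(=O)C(C)C)C[C@@]2(C)[C@@H]3[C@@H](O[Si](C)(C)C(C)(C)C)CC(=C)[C@H]2[C@@H]3C1(C)C)P(=O)(OCC(F)(F)F)OCC(F)(F)F
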